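**Retrosynthetic overview**

1. The (2S)-flavanone is cut at C2–C1' (ring C to ring B): rhodium-catalysed asymmetric 1,4-addition of chromenylboronic acid 10 to the silyl-protected 8-prenylchromone 14. Rings A and C are bought as 7-hydroxychromone, and the C8 prenyl comes from O-reverse-prenylation and Claisen rearrangement.
2. Ring D (the dimethylpyran fused to ring B; chromene numbering O1, C2, C3, C4, C4a … C8a) is cut at C4–C3 and at O1–C2: a salicylaldehyde plus (2-methylprop-1-enyl)boronic acid. The C8 prenyl is traced back through a [3,3] shift to the same oxygen, so one aryl 1,1-dimethylallyl ether (4) gives the whole B/D unit in one flask.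
3. Enabling feature: O1 sits on C8a of ring B, whose two ortho neighbours are C4a (carrying C4 as a formyl carbon) and C8 (free). This one oxygen hands over the prenyl group, then binds boron to deliver the alkenyl group to C4, then closes onto C2 as the ortho-quinone methide oxygen.
4. Order of ring formation: ring D on ring B (step 3); rings A and C purchased; C2 stereocentre in step 8; desilylation last.

Key step: step 3

Remark: the target stereocentre (C2 of ring C) is S. The sense of induction in step 8 is assumed from the model for (S)-biaryl diphosphines and cyclic enones; if a model run shows the opposite sense, the (R)-ligand is used.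

**Route**

Step 1
Reactants: 1 2-methylbut-3-en-2-ol
Product: 2 2-methylbut-3-en-2-yl 2-methylpropyl carbonate
Conditions: n-BuLi, THF, −78 to 0 °C; then ClCO2i-Bu, 0 °C to rt
Reagents that add atoms: isobutyl chloroformate, CC(C)COC(=O)Cl
Why: The lithium alkoxide of the tertiary allylic alcohol should be acylated cleanly by the chloroformate (standard mixed-carbonate formation).

Step 2
Reactants: 3 5-bromo-2-hydroxybenzaldehyde; 2 2-methylbut-3-en-2-yl 2-methylpropyl carbonate
Product: 4 5-bromo-2-[(2-methylbut-3-en-2-yl)oxy]benzaldehyde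
Conditions: Pd(PPh3)4 (5 mol %), THF, 0 °C
Reagents that add atoms: none
Why: In this Tsuji–Trost O-allylation zerovalent palladium ionises the tertiary carbonate, the released isobutoxide deprotonates the phenol, and at 0 °C the phenoxide should attack the more substituted allyl terminus to give the tertiary ether, while oxidative addition into the aryl bromide is too slow to compete.

Step 3
Reactants: 4 5-bromo-2-[(2-methylbut-3-en-2-yl)oxy]benzaldehyde; 5 (2-methylprop-1-en-1-yl)boronic acid
Product: 9 6-bromo-2,2-dimethyl-8-(3-methylbut-2-en-1-yl)-2H-chromene, via salicylaldehyde 6 (not isolated), via allylic amine 7 (not isolated), via ortho-quinone methide 8 (not isolated)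
Conditions: 1,4-dioxane, 120 °C (sealed); then 5 (1.5 equiv), Bn2NH (40 mol %), 90 °C, same flask
Reagents that add atoms: none
Why: Heating 4 should trigger an aromatic Claisen rearrangement ([3,3]) of the 1,1-dimethylallyl ether to the only free ortho carbon, and tautomerisation gives salicylaldehyde 6 with the prenyl group in place and, only now, a free phenol beside the formyl group. Dibenzylamine then condenses with the aldehyde to an iminium ion while the phenoxide binds boronic acid 5 as a tetracoordinate boronate, so the 2-methylprop-1-enyl group is delivered intramolecularly to the iminium carbon (Petasis borono-Mannich reaction), making the C4–C3 bond in allylic amine 7. At 90 °C 7 should expel dibenzylamine, which re-enters the cycle, to give the vinyl ortho-quinone methide 8, whose 1-oxatriene (carbonyl O, C8a, C4a, C4, C3, C2) closes ring D by thermal disrotatory oxa-6π electrocyclisation, forming O1–C2 and restoring the aromaticity of ring B. The closest known reaction types are the thermal rearrangement of aryl 1,1-dimethylallyl ethers to ortho-prenylphenols and the amine-catalysed Petasis synthesis of 2H-chromenes from salicylaldehydes and alkenylboronic acids. No stereocentre is formed, since C2 carries two methyl groups and the E and Z forms of 8 interconvert with only the Z form able to close. The selectivity needed is regiocontrol of the sigmatropic shift, secured by the formyl group on the other ortho carbon and bromine on the para carbon, and chemoselective alkenyl transfer, secured because it requires the boronate on the neighbouring phenoxide.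

Step 4
Reactants: 9 6-bromo-2,2-dimethyl-8-(3-methylbut-2-en-1-yl)-2H-chromene
Product: 10 [2,2-dimethyl-8-(3-methylbut-2-en-1-yl)-2H-chromen-6-yl]boronic acid
Conditions: n-BuLi, THF, −78 °C; B(Oi-Pr)3, −78 °C to rt; aq. HCl (1 M), 0 °C
Reagents that add atoms: triisopropyl borate, CC(C)OB(OC(C)C)OC(C)C
Why: Bromine–lithium exchange at −78 °C should outrun allylic or benzylic deprotonation, and the aryllithium is trapped by the borate and hydrolysed to the boronic acid (lithiation–borylation).

Step 5
Reactants: 11 7-hydroxy-4H-chromen-4-one; 2 2-methylbut-3-en-2-yl 2-methylpropyl carbonate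
Product: 12 7-[(2-methylbut-3-en-2-yl)oxy]-4H-chromen-4-one
Conditions: Pd(PPh3)4 (5 mol %), THF, 0 °C
Reagents that add atoms: none
Why: The same Tsuji–Trost O-allylation should apply, because the acidic 7-hydroxyl (a vinylogous acid) is deprotonated by the released isobutoxide and attacks the tertiary terminus of the π-allyl complex of palladium.

Step 6
Reactants: 12 7-[(2-methylbut-3-en-2-yl)oxy]-4H-chromen-4-one
Product: 13 7-hydroxy-8-(3-methylbut-2-en-1-yl)-4H-chromen-4-one
Conditions: PhNEt2, 130 °C
Reagents that add atoms: none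
Why: The aromatic Claisen rearrangement ([3,3], chair transition state) of a 7-allyloxy benzopyranone should go mainly to C8, the ortho carbon with the higher double-bond character to C7, and tautomerisation then gives the 8-prenyl phenol.

Step 7
Reactants: 13 7-hydroxy-8-(3-methylbut-2-en-1-yl)-4H-chromen-4-one
Product: 14 7-[(tert-butyldimethylsilyl)oxy]-8-(3-methylbut-2-en-1-yl)-4H-chromen-4-one
Conditions: TBSCl, imidazole, DMF, rt
Reagents that add atoms: tert-butyldimethylsilyl chloride, CC(C)(C)[Si](C)(C)Cl
Why: Standard silylation of the phenol should proceed readily and prevents formation of a deactivating phenoxide in the conjugate addition.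

Step 8
Reactants: 14 7-[(tert-butyldimethylsilyl)oxy]-8-(3-methylbut-2-en-1-yl)-4H-chromen-4-one; 10 [2,2-dimethyl-8-(3-methylbut-2-en-1-yl)-2H-chromen-6-yl]boronic acid
Product: 15 (2S)-7-[(tert-butyldimethylsilyl)oxy]-2-[2,2-dimethyl-8-(3-methylbut-2-en-1-yl)-2H-chromen-6-yl]-8-(3-methylbut-2-en-1-yl)-2,3-dihydro-4H-chromen-4-one
Conditions: [Rh(OH)(cod)]2 (2.5 mol %), (S)-MeO-F12-BIPHEP [(S)-6,6'-dimethoxy-2,2'-bis(bis(3,4,5-trifluorophenyl)phosphino)biphenyl] (6 mol %), toluene/H2O, 50 °C
Reagents that add atoms: none
Why: In this Hayashi–Miyaura asymmetric 1,4-addition the aryl group on monovalent rhodium bound to the electron-poor (S)-diphosphine should insert the chromone C2=C3 bond from one enantioface, which by the model for (S)-biaryl diphosphines and cyclic enones sets C2 as S, while the trisubstituted and chromene alkenes are too unreactive to insert.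

Step 9
Reactants: 15 (2S)-7-[(tert-butyldimethylsilyl)oxy]-2-[2,2-dimethyl-8-(3-methylbut-2-en-1-yl)-2H-chromen-6-yl]-8-(3-methylbut-2-en-1-yl)-2,3-dihydro-4H-chromen-4-one
Product: 16 (2S)-2-[2,2-dimethyl-8-(3-methylbut-2-en-1-yl)-2H-chromen-6-yl]-7-hydroxy-8-(3-methylbut-2-en-1-yl)-2,3-dihydro-4H-chromen-4-one
Conditions: TBAF, AcOH (1:1), THF, 0 °C
Reagents that add atoms: none
Why: Fluoride-mediated cleavage of the aryl silyl ether buffered with acetic acid should free the phenol without the base-triggered retro-oxa-Michael ring opening that would scramble C2, and without acid strong enough to cyclise the prenyl groups.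

**Compound list**

1 | 2-methylbut-3-en-2-ol | CC(C)(O)C=C | starting material
2 | 2-methylbut-3-en-2-yl 2-methylpropyl carbonate | CC(C)COC(=O)OC(C)(C)C=C | intermediate
3 | 5-bromo-2-hydroxybenzaldehyde | O=Cc1cc(Br)ccc1O | starting material
4 | 5-bromo-2-[(2-methylbut-3-en-2-yl)oxy]benzaldehyde | O=Cc1cc(Br)ccc1OC(C)(C)C=C | intermediate
5 | (2-methylprop-1-en-1-yl)boronic acid | CC(C)=CB(O)O | starting material
6 | 5-bromo-2-hydroxy-3-(3-methylbut-2-en-1-yl)benzaldehyde (not isolated) | O=Cc1cc(Br)cc(CC=C(C)C)c1O | intermediate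
7 | racemic 4-bromo-2-[1-(dibenzylamino)-3-methylbut-2-en-1-yl]-6-(3-methylbut-2-en-1-yl)phenol (not isolated) | CC(C)=CCc1cc(Br)cc(C(C=C(C)C)N(Cc2ccccc2)Cc2ccccc2)c1O | intermediate
8 | 4-bromo-6-(3-methylbut-2-en-1-ylidene)-2-(3-methylbut-2-en-1-yl)cyclohexa-2,4-dien-1-one (not isolated) | O=C1C(CC=C(C)C)=CC(Br)=CC1=CC=C(C)C | intermediate
9 | 6-bromo-2,2-dimethyl-8-(3-methylbut-2-en-1-yl)-2H-chromene | CC(C)=CCc1cc(Br)cc2c1OC(C)(C)C=C2 | intermediate
10 | [2,2-dimethyl-8-(3-methylbut-2-en-1-yl)-2H-chromen-6-yl]boronic acid | CC(C)=CCc1cc(B(O)O)cc2c1OC(C)(C)C=C2 | intermediate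
11 | 7-hydroxy-4H-chromen-4-one | O=c1ccoc2cc(O)ccc12 | starting material
12 | 7-[(2-methylbut-3-en-2-yl)oxy]-4H-chromen-4-one | O=c1ccoc2cc(OC(C)(C)C=C)ccc12 | intermediate
13 | 7-hydroxy-8-(3-methylbut-2-en-1-yl)-4H-chromen-4-one | O=c1ccoc2c(CC=C(C)C)c(O)ccc12 | intermediate
14 | 7-[(tert-butyldimethylsilyl)oxy]-8-(3-methylbut-2-en-1-yl)-4H-chromen-4-one | O=c1ccoc2c(CC=C(C)C)c(O[Si](C)(C)C(C)(C)C)ccc12 | intermediate
15 | (2S)-7-[(tert-butyldimethylsilyl)oxy]-2-[2,2-dimethyl-8-(3-methylbut-2-en-1-yl)-2H-chromen-6-yl]-8-(3-methylbut-2-en-1-yl)-2,3-dihydro-4H-chromen-4-one | CC(C)=CCc1cc([C@@H]2CC(=O)c3ccc(O[Si](C)(C)C(C)(C)C)c(CC=C(C)C)c3O2)cc2c1OC(C)(C)C=C2 | intermediate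
16 | (2S)-2-[2,2-dimethyl-8-(3-methylbut-2-en-1-yl)-2H-chromen-6-yl]-7-hydroxy-8-(3-methylbut-2-en-1-yl)-2,3-dihydro-4H-chromen-4-one | CC(C)=CCc1cc([C@@H]2CC(=O)c3ccc(O)c(CC=C(C)C)c3O2)cc2c1OC(C)(C)C=C2 | target

**Step count and risks**

Total step count: 9. Longest linear sequence: 6 (steps 1, 2, 3, 4, 8, 9, or steps 1, 5, 6, 7, 8, 9).

Steps most likely to fail:

Step 3. The tertiary ether may ionise and lose isoprene before the [3,3] shift, and boron-to-carbon transfer of the β,β-disubstituted alkenyl group may be slow enough for protodeboronation to win. Fallback: setting out from 4, the Claisen rearrangement is run on its own (Eu(fod)3 cat., CHCl3, 50 °C) and salicylaldehyde 6 is isolated. Treatment of 6 with 2-methylprop-1-enylmagnesium bromide (2.2 equiv, THF, 0 °C) should give the allylic alcohol 4-bromo-2-(1-hydroxy-3-methylbut-2-en-1-yl)-6-(3-methylbut-2-en-1-yl)phenol F1. Brief heating of F1 in toluene (80 °C, cat. PPTS) should dehydrate it to the same ortho-quinone methide 8, which closes to 9, where the route is rejoined.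

Step 8. Facial discrimination by the hindered, electron-rich aryl rhodium species may be incomplete, protodeboronation may outrun insertion with the chiral phosphine, and ring opening could erode the enantiomeric purity. Fallback: setting out from 14 and 10, addition with ligand-free [Rh(OH)(cod)]2 (dioxane/H2O, 40 °C) should give the racemic flavanone 7-[(tert-butyldimethylsilyl)oxy]-2-[2,2-dimethyl-8-(3-methylbut-2-en-1-yl)-2H-chromen-6-yl]-8-(3-methylbut-2-en-1-yl)-2,3-dihydro-4H-chromen-4-one F2. Kinetic resolution by asymmetric transfer hydrogenation (RuCl[(R,R)-TsDPEN](p-cymene), HCO2H/Et3N, rt; catalyst antipode to be confirmed on a model) is expected to reduce the 2R enantiomer to the cis alcohol (2R,4R)-7-[(tert-butyldimethylsilyl)oxy]-2-[2,2-dimethyl-8-(3-methylbut-2-en-1-yl)-2H-chromen-6-yl]-8-(3-methylbut-2-en-1-yl)-3,4-dihydro-2H-chromen-4-ol F3. The unreduced 2S ketone is then separated by chromatography, and the route is rejoined at 15.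

Step 6. The allyl group may migrate to C6 instead of C8, or the ether may fragment with loss of isoprene. Fallback: setting out from 11, iodination (I2, KI, aq. NH3, 0 °C) should give 7-hydroxy-8-iodo-4H-chromen-4-one F4. Stille coupling of F4 with tributyl(3-methylbut-2-en-1-yl)stannane (Pd(PPh3)4, DMF, 90 °C) should attach the prenyl group through its primary carbon, and the route is rejoined at 13.

**Further compounds**

F1 | step 3 | 4-bromo-2-(1-hydroxy-3-methylbut-2-en-1-yl)-6-(3-methylbut-2-en-1-yl)phenol | CC(C)=CCc1cc(Br)cc(C(O)C=C(C)C)c1O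
F2 | step 8 | racemic 7-[(tert-butyldimethylsilyl)oxy]-2-[2,2-dimethyl-8-(3-methylbut-2-en-1-yl)-2H-chromen-6-yl]-8-(3-methylbut-2-en-1-yl)-2,3-dihydro-4H-chromen-4-one | CC(C)=CCc1cc(C2CC(=O)c3ccc(O[Si](C)(C)C(C)(C)C)c(CC=C(C)C)c3O2)cc2c1OC(C)(C)C=C2
F3 | step 8 | (2R,4R)-7-[(tert-butyldimethylsilyl)oxy]-2-[2,2-dimethyl-8-(3-methylbut-2-en-1-yl)-2H-chromen-6-yl]-8-(3-methylbut-2-en-1-yl)-3,4-dihydro-2H-chromen-4-ol | CC(C)=CCc1cc([C@H]2C[C@@H](O)c3ccc(O[Si](C)(C)C(C)(C)C)c(CC=C(C)C)c3O2)cc2c1OC(C)(C)C=C2
F4 | step 6 | 7-hydroxy-8-iodo-4H-chromen-4-one | O=c1ccoc2c(I)c(O)ccc12
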